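## Structural features

1. The target has no saturated ring. Ring A (C1–C6, 4-OH, 3-OMe) and ring B (C1'–C6', 3',5'-di-OMe, 4'-O) sit at the ends of the chain C7–C8(C9H3)–C8'(C9'H3)–C7'. Ring C (C1''–C6'', 4''-OH, 3''-OMe) sits on the unit C7''(OH)–C8''(C9''H3), whose C8'' is bound to O4' of ring B.
2. The four stereocentres form two vicinal pairs, C8/C8' and C7''/C8''. They lie seven bonds apart across ring B, so neither pair can steer the other, and isomers that differ only in the relation between the pairs cannot be expected to separate.
3. The pair C8/C8' is (S,R), the meso-type arrangement. The chain C7–C8–C8'–C7' with C9 and C9' has a local mirror plane, which is broken only by the difference between ring A and ring B (the C5' methoxy group and the O4' substituent).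
4. These two centres carry only carbon and hydrogen, so no heteroatom is at hand to direct a reagent or to correct a wrong configuration later.
5. The key step exploits this latent mirror symmetry of C7–C8–C8'–C7'. The absolute configuration of C8 and C8' reduces to the question of which end of a meso dimethyl-C4 unit receives ring A.
6. The pair C7''/C8'' is threo (S,S). Its ether oxygen O4' lies between the methoxy groups at C3' and C5' and is a hindered, weak nucleophile, and threo is the isomer that chelate-controlled hydride delivery does not give.
7. Three features are fragile: the p-hydroxybenzylic alcohol at C7'' (ionisation in acid, quinone methide formation in base, hydrogenolysis), the two electron-rich free phenols (oxidation), and any C7'' ketone precursor, whose C8''–H is acidic.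
8. The real difficulty is absolute control over the handle-free pseudo-meso pair C8/C8' together with the differentiation of the two chain ends. The hindered threo ether comes second.

## Logic of the disconnections

**21 ⇒ 20.**
- Bonds cut: O4–H, O4''–H and O7''–H are traced back to three O–Si bonds.
- Reason: every acidic proton must be absent when the halves are joined, and the C7'' alcohol tolerates neither acid nor hydrogenolysis.
- Gain: none in the skeleton, but the last step becomes one operation.
- Demand: a release that is neither acidic, nor reductive, nor strongly basic.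

**20 ⇒ 10 + 18 (through 19).**
- Bond cut: C7'–C1' (sp3–sp2).
- Reason: it lies between the two stereochemical pairs, touches no stereocentre and divides the molecule into halves of equal size.
- Gain: a four-centre problem becomes two independent two-centre problems, and the longest linear sequence is halved.
- Demand: a primary, β-branched alkyl metal must couple faster than it loses a β-hydrogen. The position C1' of 18, flanked by C2'–H and C6'–H, is unhindered and helps.

**18 ⇒ 17 ⇒ 16.**
- Bonds cut: O7''–Si and C7''–H.
- Reason: C7'' is best set last in its half, next to an existing C8'', where catalyst and substrate can act in the same sense.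
- Gain: one stereocentre less.
- Demand: hydride delivery without a chelating cation and without enolisation at C8''.

**16 ⇒ 14 + 2 (through 15).**
- Bond cut: C7''–C1''.
- Reason: ring C then comes from the same 2 that supplies ring A.
- Gain: one aryl building block serves twice.
- Demand: single addition to the acyl group, no halogen–metal exchange at C1'–Br, and no loss of configuration at C8''.

**14 ⇒ 13 ⇒ 11 + 12.**
- Bond cut: C8''–O4' (and the amide C–N).
- Reason: the hindered O4' meets the smallest possible secondary electrophile, activated by the adjacent carbonyl group, and the stereocentre is bought.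
- Gain: C8'' comes from the chiral pool.
- Demand: clean inversion at C8''.

**10 ⇒ 9 ⇒ 8 ⇒ 7.**
- Bonds cut: C7'–I, the C7'–H bonds and the C7–H bonds (changes of oxidation level only).
- Reason: the two chain ends of 7 already differ (ketone at C7, carboxyl at C7'), so each is adjusted without protecting the other.
- Gain: none in the skeleton.
- Demand: C8 (next to the ketone) and C8' (next to the carboxyl group) must not epimerise.

**7 ⇒ 2 + 4 (through 5 and 6), the key disconnection.**
- Bond cut: C7–C1.
- Reason: removing ring A from 7 and closing the two acyl ends over one oxygen restores the mirror plane.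
- Gain: the precursor 4 is achiral, has six carbons and already holds C7, C8, C8', C7', C9 and C9' with the correct relative configuration.
- What the forward step settles at once: the absolute configuration of C8 and C8', the differentiation of the chain ends, and the bond to ring A.
- Demand: a catalyst that tells the two enantiotopic carbonyl groups of 4 apart and stops after one addition.
- In one sentence, the route is the ligand-controlled opening of 4 by 6. That sentence does not fit the plan of Alternative 1.

**4 ⇒ 3 and 2 ⇒ 1.**
- Bonds cut: the anhydride C–O bond and the O4–Si bond.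
- Reason and gain: both precursors are commercial, and the meso relation of C8/C8' is bought with 3.
- Demand: ring closure without enolisation.

## Other disconnections considered

**Alternative 1:** (the first that comes to mind)
- Cut: C8''–O4' last.
- Forward key step: the complete lignan phenol A1 displaces bromide from the racemic bromoketone A2 in an SN2 reaction. This gives the keto ether A3, which is reduced with a simple hydride.
- C8'' would be formed without control, seven bonds from the nearest stereocentre, so A3 is expected as a pair of epimers that differ only in the relation of remote centres.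
- A borohydride with a coordinating cation should lean towards erythro, the wrong relative configuration.
- A1 needs C8 and C8' set one after the other (two auxiliary cycles or a lactone route), and the whole sequence is linear on the most valuable intermediate.
- The chosen plan sets C8 and C8' in one catalytic event and joins two equal halves.

**Alternative 2:** (biomimetic)
- Cut: C8''–O4' and C7''–O together.
- Forward key step: one-electron oxidation of a mixture of the bisphenol A4 and (E)-isoeugenol A5. The O4' radical couples with the C8'' radical to give the quinone methide A6, and water adds at C7''.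
- This is the shortest conceivable endgame.
- A4 carries a second oxidisable phenol on ring A, and the radical of A5 is expected to prefer self-coupling.
- C8'' arises in a radical–radical encounter with no chiral influence within reach.
- Water adds to the planar A6 under the weak control of C8'' alone, which for ethers of 2,6-dimethoxyphenols should favour erythro.
- The brevity would be paid for with a statistical set of stereoisomers.

**Alternative 3:** ([3,3]-sigmatropic)
- Cut: C8–C8'.
- Forward key step: Ireland–Claisen rearrangement of the crotyl ester A7 to the acid A8. A chair transition state sets C8 and C8' together.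
- A7 is achiral, so absolute control needs a stoichiometric chiral controller or a chiral secondary allylic alcohol. The meso-type relation further depends on the enolate geometry.
- In A8, C9 is a carboxyl group (about three operations to a methyl group). The vinyl group also holds one carbon too many (cleavage, aryl addition, benzylic deoxygenation).
- The step builds a bond that can be bought in 3, and it leaves both ends at the wrong oxidation level.

Key step: step 3

Assumption: the ligand antipode that sends the aryl group to the carbonyl carbon bound to the (R)-configured ring carbon of 4 is the one used; both antipodes of the TADDOL-derived ligand are equally available.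

## Steps

Step 1
Reactants: 1 4-bromo-2-methoxyphenol
Product: 2 (4-bromo-2-methoxyphenoxy)triisopropylsilane
Conditions: TIPSCl, imidazole, DMF, rt
Reagents that add atoms: chlorotriisopropylsilane (TIPSCl), CC(C)[Si](Cl)(C(C)C)C(C)C
Why: Standard imidazole-assisted silylation of a phenol. The bulky aryl silyl ether is chosen because it has to survive n-BuLi, Mg, TFA, BH3 and zinc and still fall to fluoride at the end; 2 serves as ring A and as ring C.

Step 2
Reactants: 3 meso-(2R,3S)-2,3-dimethylbutanedioic acid
Product: 4 cis-(3R,4S)-3,4-dimethyloxolane-2,5-dione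
Conditions: AcCl (neat), reflux, 2 h; evaporation
Reagents that add atoms: none
Why: Cyclodehydration of a 1,2-diacid through its mixed acetic anhydride, with a fast five-membered ring closure. At the boiling point of acetyl chloride no enolisation is expected, so the meso relation of 3 appears as the cis relation of the two methyl groups of 4.

Step 3
Reactants: 2 (4-bromo-2-methoxyphenoxy)triisopropylsilane; 4 cis-(3R,4S)-3,4-dimethyloxolane-2,5-dione
Product: 7 (2S,3R)-4-[3-methoxy-4-(triisopropylsilyloxy)phenyl]-2,3-dimethyl-4-oxobutanoic acid, via aryllithium 5 (not isolated), via arylzinc triflate 6 (not isolated)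
Conditions: 2, n-BuLi, THF, −78 °C; Zn(OTf)2, −78 °C → rt; then 4, [Rh(cod)Cl]2 (4 mol %), TADDOL-derived P–NMe2 phosphoramidite (8 mol %, the antipode giving the (2S,3R) acid), THF, 50 °C; then 1 M HCl
Reagents that add atoms: n-butyllithium, [Li]CCCC (its lithium stands in 5 only); zinc triflate, [Zn+2].[O-]S(=O)(=O)C(F)(F)F.[O-]S(=O)(=O)C(F)(F)F (its zinc and one triflate stand in 6 only)
Why: Bromine–lithium exchange and transmetalation give 6, a non-basic aryl donor that should open 4 only slowly by itself. The aryl group passes from zinc to the monovalent rhodium–phosphoramidite complex, this species inserts into one of the two enantiotopic C(acyl)–O bonds of 4 to give a trivalent acyl(aryl)rhodium carboxylate, and reductive elimination forms C7–C1 and releases the zinc carboxylate of 7. The closest known reaction type is the transition-metal-catalysed enantioselective desymmetrising cross-coupling of cyclic meso anhydrides with organozinc reagents, which covers succinic anhydrides and arylzinc donors. No ring is closed; the oxolanedione ring is opened. No bond at C8 or C8' is touched, so their relative (meso-type) configuration is that of 4, and their absolute configuration is decided only by which carbonyl group reacts, that is, by the chiral pocket of the TADDOL backbone in the C–O insertion. The step needs enantiotopic-group selectivity (ligand), a single addition (aryl ketone and zinc carboxylate are inert to arylzinc reagents) and configurational integrity at C8 (no base stronger than a carboxylate is present). The product has its two ends differentiated as ketone (C7) and acid (C7'). Because the chain is pseudo-meso, opening at the other carbonyl group could also be put to use by introducing ring B first.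

Step 4
Reactants: 7 (2S,3R)-4-[3-methoxy-4-(triisopropylsilyloxy)phenyl]-2,3-dimethyl-4-oxobutanoic acid
Product: 8 (2S,3S)-4-[3-methoxy-4-(triisopropylsilyloxy)phenyl]-2,3-dimethylbutanoic acid
Conditions: Et3SiH (3 equiv), TFA/CH2Cl2 (1:1), 0 °C → rt
Reagents that add atoms: none
Why: Ionic hydrogenation (Kursanov–Parnes reduction): the protonated ketone takes up hydride, the benzylic alcohol ionises to a cation stabilised by the para silyloxy group, and a second hydride gives the C7 methylene. Carboxyl group, aryl silyl ether and methoxy group are inert, and excess silane at low temperature lets hydride transfer outrun enolisation, so C8 is kept (the change of descriptor is only a change of priorities).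

Step 5
Reactants: 8 (2S,3S)-4-[3-methoxy-4-(triisopropylsilyloxy)phenyl]-2,3-dimethylbutanoic acid
Product: 9 (2S,3S)-4-[3-methoxy-4-(triisopropylsilyloxy)phenyl]-2,3-dimethylbutan-1-ol
Conditions: BH3·THF, THF, 0 °C → rt; then H2O
Reagents that add atoms: none
Why: Chemoselective borane reduction of a carboxylic acid through its acyloxyborane. The medium is not basic, so C8' next to the carboxyl group cannot epimerise, and the silyl ether is untouched.

Step 6
Reactants: 9 (2S,3S)-4-[3-methoxy-4-(triisopropylsilyloxy)phenyl]-2,3-dimethylbutan-1-ol
Product: 10 {4-[(2S,3S)-4-iodo-2,3-dimethylbutyl]-2-methoxyphenoxy}triisopropylsilane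
Conditions: I2, PPh3, imidazole, CH2Cl2, 0 °C → rt
Reagents that add atoms: iodine, [I][I]
Why: Appel-type iodination: iodide displaces the alkoxyphosphonium group at the primary carbon C7' in an SN2 reaction. No stereocentre takes part.

Step 7
Reactants: 11 4-bromo-2,6-dimethoxyphenol; 12 methyl (2R)-2-hydroxypropanoate (methyl (R)-lactate)
Product: 13 methyl (2S)-2-(4-bromo-2,6-dimethoxyphenoxy)propanoate
Conditions: PPh3, DIAD, THF, 0 °C → rt
Reagents that add atoms: none
Why: Mitsunobu etherification: the phenoxide attacks the oxyphosphonium salt of the lactate with inversion (R → S), which sets C8''. The adjacent ester speeds up the SN2 path and suppresses ionisation, and the small electrophile makes up for the two ortho methoxy groups of the phenol.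

Step 8
Reactants: 13 methyl (2S)-2-(4-bromo-2,6-dimethoxyphenoxy)propanoate
Product: 14 (2S)-2-(4-bromo-2,6-dimethoxyphenoxy)-N-methoxy-N-methylpropanamide
Conditions: MeNH(OMe)·HCl, i-PrMgCl, THF, −20 → 0 °C; then 1 M HCl
Reagents that add atoms: N,O-dimethylhydroxylamine hydrochloride, CNOC.Cl
Why: Weinreb amide formation by aminolysis of the ester with the chloromagnesium amide made in the flask. At this temperature acyl transfer should be faster than enolisation at C8'', and i-PrMgCl does not exchange with an electron-rich aryl bromide.

Step 9
Reactants: 14 (2S)-2-(4-bromo-2,6-dimethoxyphenoxy)-N-methoxy-N-methylpropanamide; 2 (4-bromo-2-methoxyphenoxy)triisopropylsilane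
Product: 16 (2S)-2-(4-bromo-2,6-dimethoxyphenoxy)-1-[3-methoxy-4-(triisopropylsilyloxy)phenyl]propan-1-one, via aryl Grignard reagent 15 (not isolated)
Conditions: 2, Mg, LiCl, THF, rt → 40 °C; then 14, THF, 0 °C; then cold 1 M HCl
Reagents that add atoms: magnesium, [Mg] (it stands in 15 only)
Why: Weinreb ketone synthesis: the five-membered magnesium chelate of the adduct holds until work-up and prevents a second addition. An aryl Grignard reagent, unlike an aryllithium, should not exchange with the C1'–Br bond at 0 °C, and the acidic quench protects the now acidic C8''–H.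

Step 10
Reactants: 16 (2S)-2-(4-bromo-2,6-dimethoxyphenoxy)-1-[3-methoxy-4-(triisopropylsilyloxy)phenyl]propan-1-one
Product: 17 (1S,2S)-2-(4-bromo-2,6-dimethoxyphenoxy)-1-[3-methoxy-4-(triisopropylsilyloxy)phenyl]propan-1-ol
Conditions: RuCl(p-cymene)[(R,R)-TsDPEN] (2 mol %), HCO2H/Et3N (5:2), CH2Cl2, 25 °C
Reagents that add atoms: none
Why: Noyori–Ikariya asymmetric transfer hydrogenation: hydride and proton pass from the ruthenium hydride–amine in an outer-sphere transition state whose face is fixed by the CH/π contact between p-cymene and ring C, and the (R,R)-catalyst gives the arrangement that is named 7''S here because C8'' outranks the aryl group. The polar Felkin–Anh preference of the (S)-ketone (C8''–OAr bond anti to the incoming hydride, no chelating cation) points to the same face, so catalyst and substrate are matched for the threo alcohol. The acidic formate medium keeps enolisation at C8'' slow.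

Step 11
Reactants: 17 (1S,2S)-2-(4-bromo-2,6-dimethoxyphenoxy)-1-[3-methoxy-4-(triisopropylsilyloxy)phenyl]propan-1-ol
Product: 18 {4-[(1S,2S)-2-(4-bromo-2,6-dimethoxyphenoxy)-1-(triethylsilyloxy)propyl]-2-methoxyphenoxy}triisopropylsilane
Conditions: TESCl, imidazole, DMF, 0 °C → rt
Reagents that add atoms: chlorotriethylsilane (TESCl), CC[Si](Cl)(CC)CC
Why: Silylation of the secondary alcohol removes the only acidic proton before the organozinc coupling. The triethylsilyl group is chosen because it leaves together with the two aryl silyl ethers in the last step.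

Step 12
Reactants: 10 {4-[(2S,3S)-4-iodo-2,3-dimethylbutyl]-2-methoxyphenoxy}triisopropylsilane; 18 {4-[(1S,2S)-2-(4-bromo-2,6-dimethoxyphenoxy)-1-(triethylsilyloxy)propyl]-2-methoxyphenoxy}triisopropylsilane
Product: 20 (7''S,8S,8'R,8''S)-3,3',3'',5'-tetramethoxy-7''-(triethylsilyloxy)-4,4''-bis(triisopropylsilyloxy)-4',8''-oxy-8,8'-sesquineolignan, via alkylzinc iodide 19 (not isolated)
Conditions: 10, Zn dust, LiCl, THF, 40 °C; decanted from zinc; then 18, Pd(OAc)2 (2 mol %), SPhos (4 mol %), THF, rt → 45 °C
Reagents that add atoms: zinc, [Zn] (it stands in 19 only)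
Why: LiCl-assisted zinc insertion into the primary iodide and Negishi sp3–sp2 cross-coupling: zerovalent palladium adds to the unhindered C1'–Br bond, and with the bulky biaryl phosphine reductive elimination should outrun β-hydride elimination. C8' is only β to the metal and C8, C7'' and C8'' are remote, so no stereocentre is at risk, and silyl and aryl ethers tolerate organozinc halides.

Step 13
Reactants: 20 (7''S,8S,8'R,8''S)-3,3',3'',5'-tetramethoxy-7''-(triethylsilyloxy)-4,4''-bis(triisopropylsilyloxy)-4',8''-oxy-8,8'-sesquineolignan
Product: 21 (+)-(7''S,8S,8'R,8''S)-4,4''-dihydroxy-3,3',3'',5'-tetramethoxy-4',8''-oxy-8,8'-sesquineolignan-7''-ol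
Conditions: TBAF, AcOH (1:1, 4 equiv each), THF, 0 °C → rt
Reagents that add atoms: none
Why: Fluoride cleaves all three Si–O bonds in one operation. The acetic acid buffer keeps the ring C phenol protonated, so it cannot expel the C7'' oxygen by the quinone methide path, and the medium is too weakly acidic to ionise the benzylic alcohol; C7'' is therefore kept.

## Compound list

1 | 4-bromo-2-methoxyphenol | COc1cc(Br)ccc1O | starting material
2 | (4-bromo-2-methoxyphenoxy)triisopropylsilane | COc1cc(Br)ccc1O[Si](C(C)C)(C(C)C)C(C)C | intermediate
3 | meso-(2R,3S)-2,3-dimethylbutanedioic acid | OC(=O)[C@H](C)[C@H](C)C(=O)O | starting material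
4 | cis-(3R,4S)-3,4-dimethyloxolane-2,5-dione | O=C1[C@H](C)[C@H](C)C(=O)O1 | intermediate
5 | [3-methoxy-4-(triisopropylsilyloxy)phenyl]lithium | COc1cc([Li])ccc1O[Si](C(C)C)(C(C)C)C(C)C | intermediate
6 | [3-methoxy-4-(triisopropylsilyloxy)phenyl]zinc triflate | COc1cc([Zn]OS(=O)(=O)C(F)(F)F)ccc1O[Si](C(C)C)(C(C)C)C(C)C | intermediate
7 | (2S,3R)-4-[3-methoxy-4-(triisopropylsilyloxy)phenyl]-2,3-dimethyl-4-oxobutanoic acid | COc1cc(C(=O)[C@H](C)[C@H](C)C(=O)O)ccc1O[Si](C(C)C)(C(C)C)C(C)C | intermediate
8 | (2S,3S)-4-[3-methoxy-4-(triisopropylsilyloxy)phenyl]-2,3-dimethylbutanoic acid | COc1cc(C[C@H](C)[C@H](C)C(=O)O)ccc1O[Si](C(C)C)(C(C)C)C(C)C | intermediate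
9 | (2S,3S)-4-[3-methoxy-4-(triisopropylsilyloxy)phenyl]-2,3-dimethylbutan-1-ol | COc1cc(C[C@H](C)[C@H](C)CO)ccc1O[Si](C(C)C)(C(C)C)C(C)C | intermediate
10 | {4-[(2S,3S)-4-iodo-2,3-dimethylbutyl]-2-methoxyphenoxy}triisopropylsilane | COc1cc(C[C@H](C)[C@H](C)CI)ccc1O[Si](C(C)C)(C(C)C)C(C)C | intermediate
11 | 4-bromo-2,6-dimethoxyphenol | COc1cc(Br)cc(OC)c1O | starting material
12 | methyl (2R)-2-hydroxypropanoate | C[C@@H](O)C(=O)OC | starting material
13 | methyl (2S)-2-(4-bromo-2,6-dimethoxyphenoxy)propanoate | COc1cc(Br)cc(OC)c1O[C@@H](C)C(=O)OC | intermediate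
14 | (2S)-2-(4-bromo-2,6-dimethoxyphenoxy)-N-methoxy-N-methylpropanamide | COc1cc(Br)cc(OC)c1O[C@@H](C)C(=O)N(C)OC | intermediate
15 | [3-methoxy-4-(triisopropylsilyloxy)phenyl]magnesium bromide | COc1cc([Mg]Br)ccc1O[Si](C(C)C)(C(C)C)C(C)C | intermediate
16 | (2S)-2-(4-bromo-2,6-dimethoxyphenoxy)-1-[3-methoxy-4-(triisopropylsilyloxy)phenyl]propan-1-one | COc1cc(Br)cc(OC)c1O[C@@H](C)C(=O)c1ccc(O[Si](C(C)C)(C(C)C)C(C)C)c(OC)c1 | intermediate
17 | (1S,2S)-2-(4-bromo-2,6-dimethoxyphenoxy)-1-[3-methoxy-4-(triisopropylsilyloxy)phenyl]propan-1-ol | COc1cc(Br)cc(OC)c1O[C@@H](C)[C@@H](O)c1ccc(O[Si](C(C)C)(C(C)C)C(C)C)c(OC)c1 | intermediate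
18 | {4-[(1S,2S)-2-(4-bromo-2,6-dimethoxyphenoxy)-1-(triethylsilyloxy)propyl]-2-methoxyphenoxy}triisopropylsilane | COc1cc(Br)cc(OC)c1O[C@@H](C)[C@@H](O[Si](CC)(CC)CC)c1ccc(O[Si](C(C)C)(C(C)C)C(C)C)c(OC)c1 | intermediate
19 | {(2S,3S)-4-[3-methoxy-4-(triisopropylsilyloxy)phenyl]-2,3-dimethylbutyl}zinc iodide | COc1cc(C[C@H](C)[C@H](C)C[Zn]I)ccc1O[Si](C(C)C)(C(C)C)C(C)C | intermediate
20 | (7''S,8S,8'R,8''S)-3,3',3'',5'-tetramethoxy-7''-(triethylsilyloxy)-4,4''-bis(triisopropylsilyloxy)-4',8''-oxy-8,8'-sesquineolignan | COc1cc(C[C@H](C)[C@H](C)Cc2cc(OC)c(O[C@@H](C)[C@@H](O[Si](CC)(CC)CC)c3ccc(O[Si](C(C)C)(C(C)C)C(C)C)c(OC)c3)c(OC)c2)ccc1O[Si](C(C)C)(C(C)C)C(C)C | intermediate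
21 | (+)-(7''S,8S,8'R,8''S)-4,4''-dihydroxy-3,3',3'',5'-tetramethoxy-4',8''-oxy-8,8'-sesquineolignan-7''-ol | COc1cc(C[C@H](C)[C@H](C)Cc2cc(OC)c(O[C@@H](C)[C@@H](O)c3ccc(O)c(OC)c3)c(OC)c2)ccc1O | target

## Step count and least certain steps

Total step count: 13.

Longest linear sequence: 7 steps. This holds for steps 1 (or 2), 3, 4, 5, 6, 12, 13, and equally for steps 7, 8, 9, 10, 11, 12, 13.

**Step 3 (key step).**
- What may go wrong: incomplete discrimination between the two enantiotopic acyl C–O bonds; an uncatalysed background opening by the arylzinc reagent; or slow transmetalation that forces a higher temperature and with it enolisation next to the new ketone.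
- Why it matters: any loss of purity here turns, after step 12, into a stereoisomer that differs only in the relation of two remote pairs.
- Remedy within the route: enrichment of 7 or 8 by crystallisation of a salt with a chiral amine.
- Fallback: it separates the desymmetrisation from the C–C bond formation. It sets out from 4 and comes back at 9.
  - Alkaloid-catalysed methanolysis of 4 ((DHQD)2AQN or its pseudo-enantiomer (DHQ)2AQN, MeOH, Et2O, −20 °C) should give the hemiester (2R,3S)-4-methoxy-2,3-dimethyl-4-oxobutanoic acid F1.
  - Oxalyl chloride with catalytic DMF converts it into methyl (2S,3R)-4-chloro-2,3-dimethyl-4-oxobutanoate F2.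
  - Acylative Negishi coupling with 6 (Pd(PPh3)4, THF, rt) gives methyl (2S,3R)-4-[3-methoxy-4-(triisopropylsilyloxy)phenyl]-2,3-dimethyl-4-oxobutanoate F3.
  - Et3SiH/TFA gives methyl (2S,3S)-4-[3-methoxy-4-(triisopropylsilyloxy)phenyl]-2,3-dimethylbutanoate F4, and LiBH4 reduces this to 9.

**Step 4.**
- What may go wrong: acid-promoted enolisation of the aryl ketone before hydride transfer, which would epimerise C8 and destroy the meso-type relation; or partial loss of the silyl group on long exposure to TFA.
- Fallback: it removes the enolisable ketone first under non-acidic conditions. It sets out from 7 and comes back at 8.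
  - NaBH4 (MeOH, 0 °C) followed by mild acidification closes the lactone (3S,4R)-5-[3-methoxy-4-(triisopropylsilyloxy)phenyl]-3,4-dimethyloxolan-2-one F5. The configuration at C5 is irrelevant.
  - Hydrogenolysis of its benzylic C–O bond (H2, Pd/C, EtOAc/AcOH) gives 8. The silyl ether tolerates these conditions.

**Step 10.**
- What may go wrong: poor facial selectivity if the bulky C8'' substituent competes with ring C for the catalyst pocket; slow reduction of the electron-rich aryl ketone; or amine-promoted enolisation that scrambles C8''.
- Fallback: C7'' is set in a C–C instead of a C–H bond formation. It sets out from 13, uses 15, and comes back at 17.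
  - DIBAL-H (CH2Cl2, −78 °C) gives (2S)-2-(4-bromo-2,6-dimethoxyphenoxy)propanal F6.
  - F6 is precomplexed with MgBr2·OEt2 and treated with 15 at −78 °C.
  - In the Cram chelate the aryl group enters from the side of the C8'' hydrogen, which leads to the same (1S,2S)-threo alcohol.

**Step 12.**
- What may go wrong: sluggish zinc insertion into the β-branched iodide; protonation of the organozinc reagent; β-hydride elimination from the alkylpalladium intermediate; or slow oxidative addition to the electron-rich aryl bromide.
- Fallback: the polarity is reversed, so no alkyl–palladium species occurs. It sets out from 18 and 10 and comes back at 20.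
  - Magnesium insertion into 18 (Mg, LiCl, THF) gives {4-[(1S,2S)-1-[3-methoxy-4-(triisopropylsilyloxy)phenyl]-1-(triethylsilyloxy)propan-2-yl]oxy-3,5-dimethoxyphenyl}magnesium bromide F7.
  - F7 displaces the primary iodide of 10 under copper catalysis (Li2CuCl4, THF/NMP, 0 °C).

## Further compounds

F1 | step 3 | (2R,3S)-4-methoxy-2,3-dimethyl-4-oxobutanoic acid | OC(=O)[C@H](C)[C@H](C)C(=O)OC
F2 | step 3 | methyl (2S,3R)-4-chloro-2,3-dimethyl-4-oxobutanoate | ClC(=O)[C@H](C)[C@H](C)C(=O)OC
F3 | step 3 | methyl (2S,3R)-4-[3-methoxy-4-(triisopropylsilyloxy)phenyl]-2,3-dimethyl-4-oxobutanoate | COc1cc(C(=O)[C@H](C)[C@H](C)C(=O)OC)ccc1O[Si](C(C)C)(C(C)C)C(C)C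
F4 | step 3 | methyl (2S,3S)-4-[3-methoxy-4-(triisopropylsilyloxy)phenyl]-2,3-dimethylbutanoate | COc1cc(C[C@H](C)[C@H](C)C(=O)OC)ccc1O[Si](C(C)C)(C(C)C)C(C)C
F5 | step 4 | (3S,4R)-5-[3-methoxy-4-(triisopropylsilyloxy)phenyl]-3,4-dimethyloxolan-2-one (both C5 epimers) | COc1cc(C2[C@H](C)[C@H](C)C(=O)O2)ccc1O[Si](C(C)C)(C(C)C)C(C)C
F6 | step 10 | (2S)-2-(4-bromo-2,6-dimethoxyphenoxy)propanal | COc1cc(Br)cc(OC)c1O[C@@H](C)C=O
F7 | step 12 | {4-[(1S,2S)-1-[3-methoxy-4-(triisopropylsilyloxy)phenyl]-1-(triethylsilyloxy)propan-2-yl]oxy-3,5-dimethoxyphenyl}magnesium bromide | COc1cc([Mg]Br)cc(OC)c1O[C@@H](C)[C@@H](O[Si](CC)(CC)CC)c1ccc(O[Si](C(C)C)(C(C)C)C(C)C)c(OC)c1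
A1 | alternative 1 | 4-[(2R,3S)-4-(4-benzyloxy-3-methoxyphenyl)-2,3-dimethylbutyl]-2,6-dimethoxyphenol | COc1cc(C[C@H](C)[C@H](C)Cc2cc(OC)c(O)c(OC)c2)ccc1OCc1ccccc1
A2 | alternative 1 | rac-2-bromo-1-(4-benzyloxy-3-methoxyphenyl)propan-1-one | CC(Br)C(=O)c1ccc(OCc2ccccc2)c(OC)c1
A3 | alternative 1 | 2-{4-[(2R,3S)-4-(4-benzyloxy-3-methoxyphenyl)-2,3-dimethylbutyl]-2,6-dimethoxyphenoxy}-1-(4-benzyloxy-3-methoxyphenyl)propan-1-one (both C8'' epimers) | COc1cc(C[C@H](C)[C@H](C)Cc2cc(OC)c(OC(C)C(=O)c3ccc(OCc4ccccc4)c(OC)c3)c(OC)c2)ccc1OCc1ccccc1
A4 | alternative 2 | 4-[(2R,3S)-4-(4-hydroxy-3-methoxyphenyl)-2,3-dimethylbutyl]-2,6-dimethoxyphenol | COc1cc(C[C@H](C)[C@H](C)Cc2cc(OC)c(O)c(OC)c2)ccc1O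
A5 | alternative 2 | (E)-isoeugenol, 2-methoxy-4-[(E)-prop-1-enyl]phenol | C/C=C/c1ccc(O)c(OC)c1
A6 | alternative 2 | 4-(2-{4-[(2R,3S)-4-(4-hydroxy-3-methoxyphenyl)-2,3-dimethylbutyl]-2,6-dimethoxyphenoxy}propylidene)-2-methoxycyclohexa-2,5-dien-1-one (quinone methide, C8'' undefined) | COc1cc(C[C@H](C)[C@H](C)Cc2cc(OC)c(OC(C)C=C3C=CC(=O)C(OC)=C3)c(OC)c2)ccc1O
A7 | alternative 3 | (E)-but-2-enyl 3-[3-methoxy-4-(triisopropylsilyloxy)phenyl]propanoate | C/C=C/COC(=O)CCc1ccc(O[Si](C(C)C)(C(C)C)C(C)C)c(OC)c1
A8 | alternative 3 | (2S,3R)-2-[3-methoxy-4-(triisopropylsilyloxy)benzyl]-3-methylpent-4-enoic acid | COc1cc(C[C@H](C(=O)O)[C@H](C)C=C)ccc1O[Si](C(C)C)(C(C)C)C(C)C
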